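An easy step first: reagent charged over starting material charged is the reagent cover, 1.50 in the noon flask, which is the flask asked about.

| setting | noon | summer | flask |
|---|---|---|---|
| starting material | 0.050 M | 0.10 M | 0.050 M |
| reagent | 0.075 M | 0.075 M | 0.0750 M |
| protic impurity | 0.025 M | 0.025 M | 0.0250 M |
| remark | the very flask that is asked about, followed so far | run made earlier |  |
| time |  |  | 40 h |

| run | time / h | starting material / % | target / % |
|---|---|---|---|
| noon | 1.50 | 82.0 | 14.4 |
| noon | 3.00 | 30.7 | 66.0 |
| noon | 5.00 | 6.6 | 87.3 |
| noon | 6.00 | 4.3 | 92.0 |
| noon | 8.00 | 0.2 | 93.7 |
| summer | 8.00 | 23.4 | 74.3 |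
| summer | 15.0 | 18.4 | 72.8 |
| summer | 25.0 | 17.5 | 73.0 |
| summer | 30.0 | 16.9 | 75.0 |
| summer | 40.0 | 14.8 | 73.5 |

(each reading ± 1 percentage point)

- the earlier runs were read with a standard deviation of 1 percentage point
- the reaction counts as stopped when no species that holds the starting material changes by six tenths of a point or more over the second half of the time

* why nothing more happens at 40 h, or that something still does (all of the starting material has reacted / the reagent has run out first / it is still moving / forward and back rates have come level)
* conversion of starting material at 40 h
* amount of target at 40 h, in percent of the starting material charged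

One thing looks wrong in the summer run. Its target reads 74.3% at 8.00 h and 73.5% at 40.0 h, yet its starting material is still there and falling, from 23.4% to 14.8%. I reckon the cover:

summer cover = 0.750, so target ceiling = 75.0%

The summer target reads close to that ceiling, so I read one reagent per target, and the late fall of starting material as a loss that makes no target.

The noon flask has a cover above one, so its ceiling is the charge itself. There the starting material reads 0.2% at 8.00 h beside 93.7% target, and the missing 6.10% I take as that same loss:

noon target at 40 h ≈ 93.9%

The forecast gives all of the starting material has reacted, conversion 100% (99% to 100%) and target 94% (92% to 96%): “so it should be fully consumed by 40 h”.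

The flask gives all of the starting material has reacted, conversion 100%, target 95.0%.

    starting material + protic impurity → quenched substrate (k = 2.20 × 10⁻⁴ M⁻¹ s⁻¹)
    starting material + reagent + by-product → target + 2 by-product (k = 0.180 M⁻² s⁻¹)
    2 reagent → self-condensation product (k = 6.90 × 10⁻⁵ M⁻¹ s⁻¹)
    starting material + reagent → target + by-product (k = 5.80 × 10⁻⁵ M⁻¹ s⁻¹)

In the noon flask, with cover 1.50, starting material stands at 0% at 40.0 h, with reagent at 20% of its own charge, and target stands at 95.0% even at 400 h. One more flask, alike but charged with 0.20 M of starting material, has cover 0.375, so its ceiling is 37.5%. It gives 36.8% target at 40.0 h, with reagent, there the limiting reagent, at 0%, and 51.1% of its starting material still unreacted.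

The numbers in the tables were generated by integration from invented constants.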